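Everything rests on opening the C6=C7 alkene of the cyclohexene ring (indene numbering: C2 ketone, C3a/C7a ring fusion, C4 acid carbon, C5 styryl carbon). Because this alkene ends at the quaternary carbon C5, the styryl group can be traced back to one of two identical vinyl groups, which leaves C5 non-stereogenic until the ring exists. A group-selective ring-closing metathesis between one of these vinyl groups and the isopropenyl group on C7a then closes the six-membered ring, creates C6=C7 and fixes C5 in a single operation. Its precursor is an all-trans 2,5-dimethylcyclopentanone with isopropenyl at C7a and, at C3a, the quaternary ester carbon C4 bonded to a 3-ethylpenta-1,4-dien-3-yl unit.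

Key step: step 15

Remark: atom labels such as C3a refer to the indene numbering of the target throughout, also for monocyclic intermediates.
Remark: the R configuration of 2 is assumed to follow from the (S)-oxazaborolidine by the usual large/small model; the enantiomeric catalyst is used if the sense proves opposite.
Remark: compounds 5 to 14 are carried as mixtures of epimers at the ester α-carbon (future C4), which becomes trigonal in step 9.

Step 1
Reactants: 1 2-methylcyclopent-2-en-1-one
Product: 2 (R)-2-methylcyclopent-2-en-1-ol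
Conditions: (S)-Me-CBS (10 mol %), BH3·SMe2, THF, −20 °C; MeOH quench
Reagents that add atoms: none
Why: Corey–Bakshi–Shibata reduction, in which the oxazaborolidine–borane complex binds the carbonyl oxygen anti to the larger methyl-substituted alkenyl arm and delivers hydride to one face, which should give the R carbinol centre whose chirality is later relayed to C3a.

Step 2
Reactants: 2 (R)-2-methylcyclopent-2-en-1-ol; 3 triethyl orthobutyrate
Product: 5 ethyl 2-[(1R)-2-methylcyclopent-2-en-1-yl]butanoate, via ketene acetal 4 (not isolated)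
Conditions: EtCO2H (cat.), excess 3, 140 °C, EtOH distilled off
Reagents that add atoms: none
Why: Johnson–Claisen rearrangement, in which the [3,3] shift of ketene acetal 4 is necessarily suprafacial on the five-membered ring, so the C–O stereocentre is traded for the new C–C stereocentre (future C3a) on the same face.

Step 3
Reactants: 5 ethyl 2-[(1R)-2-methylcyclopent-2-en-1-yl]butanoate
Product: 7 ethyl 2-[(1S,2S,3S)-3-hydroxy-2-methylcyclopentyl]butanoate, via alkylborane 6 (not isolated)
Conditions: BH3·THF, THF, 0 °C to rt; then 30% H2O2, 3 M NaOH, 0 °C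
Reagents that add atoms: hydrogen peroxide, OO
Why: Hydroboration–oxidation, in which borane adds syn to the trisubstituted ring alkene from the face opposite the branched side chain with boron on the less substituted carbon (future C2), placing the ring methyl (C3) cis to the side chain and, after oxidation with retention, the hydroxyl trans to both.

Step 4
Reactants: 7 ethyl 2-[(1S,2S,3S)-3-hydroxy-2-methylcyclopentyl]butanoate
Product: 8 ethyl 2-[(1S,2S,3S)-3-(tert-butyldimethylsilyloxy)-2-methylcyclopentyl]butanoate
Conditions: TBSCl, imidazole, DMF, rt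
Reagents that add atoms: tert-butyldimethylsilyl chloride, CC(C)(C)[Si](C)(C)Cl
Why: Standard silylation of a secondary alcohol, which masks the C2 oxygen through the coming enolate chemistry and creates no stereocentre.

Step 5
Reactants: 8 ethyl 2-[(1S,2S,3S)-3-(tert-butyldimethylsilyloxy)-2-methylcyclopentyl]butanoate
Product: 9 2-[(1S,2S,3S)-3-(tert-butyldimethylsilyloxy)-2-methylcyclopentyl]butanoic acid
Conditions: LiOH·H2O, THF/MeOH/H2O, 50 °C; cold 1 M HCl to pH 3–4
Reagents that add atoms: lithium hydroxide, [Li+].[OH-]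
Why: Saponification of an ethyl ester, which the TBS ether tolerates and in which epimerisation at the α-carbon is of no consequence.

Step 6
Reactants: 10 ethyl pent-2-ynoate
Product: 12 ethyl (2E)-3-ethylpenta-2,4-dienoate, via alkenylcopper adduct 11 (not isolated)
Conditions: CH2=CHMgBr (2.2 equiv), CuI (1.1 equiv), THF, −78 °C; MeOH at −78 °C, then aq. NH4Cl
Reagents that add atoms: vinylmagnesium bromide, C=C[Mg]Br
Why: Conjugate carbocupration of an ynoate, in which vinyl and copper add syn across the triple bond and cold protonation of 11 retains the geometry to give the 2E dienoate (this geometry ends in no stereocentre later).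

Step 7
Reactants: 12 ethyl (2E)-3-ethylpenta-2,4-dienoate
Product: 13 (2E)-3-ethylpenta-2,4-dien-1-ol
Conditions: DIBAL-H (2.2 equiv), CH2Cl2, −78 °C; Rochelle salt
Reagents that add atoms: none
Why: DIBAL-H 1,2-reduction of the conjugated ester to the primary allylic alcohol at low temperature, leaving the diene untouched.

Step 8
Reactants: 9 2-[(1S,2S,3S)-3-(tert-butyldimethylsilyloxy)-2-methylcyclopentyl]butanoic acid; 13 (2E)-3-ethylpenta-2,4-dien-1-ol
Product: 14 (2E)-3-ethylpenta-2,4-dien-1-yl 2-[(1S,2S,3S)-3-(tert-butyldimethylsilyloxy)-2-methylcyclopentyl]butanoate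
Conditions: EDC·HCl, DMAP, CH2Cl2, 0 °C to rt
Reagents that add atoms: none
Why: Steglich-type carbodiimide esterification of a primary allylic alcohol under non-acidic conditions that spare the ionisable dienyl unit and the silyl ether.

Step 9
Reactants: 14 (2E)-3-ethylpenta-2,4-dien-1-yl 2-[(1S,2S,3S)-3-(tert-butyldimethylsilyloxy)-2-methylcyclopentyl]butanoate
Product: 17 (2S)-2-[(1S,2S,3S)-3-(tert-butyldimethylsilyloxy)-2-methylcyclopentyl]-2,3-diethyl-3-ethenylpent-4-enoic acid, via silyl ketene acetal 15 (not isolated), via trimethylsilyl ester 16 (not isolated)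
Conditions: LDA, THF–DMPU, −78 °C; TMSCl–Et3N; −78 to 65 °C; brief dilute aq. HCl work-up
Reagents that add atoms: none
Why: Ireland–Claisen rearrangement, in which the tetrasubstituted silyl ketene acetal 15 moves the dienyl group through a six-membered transition state to forge the C4–C5 bond between two fully substituted carbons (C5 gains two identical vinyl groups, so ketene acetal and diene geometry do not matter), and C4 is set by face selection: with H-3a eclipsing the ketene acetal and the C4 ethyl group under the ring, the cis C3 methyl shields one face and the dienyl terminus should arrive from the open C7a methylene side, which is the configuration required.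

Step 10
Reactants: 17 (2S)-2-[(1S,2S,3S)-3-(tert-butyldimethylsilyloxy)-2-methylcyclopentyl]-2,3-diethyl-3-ethenylpent-4-enoic acid
Product: 18 methyl (2S)-2-[(1S,2S,3S)-3-(tert-butyldimethylsilyloxy)-2-methylcyclopentyl]-2,3-diethyl-3-ethenylpent-4-enoate
Conditions: MeI, K2CO3, DMF, rt
Reagents that add atoms: iodomethane, CI
Why: SN2 O-alkylation of the carboxylate, which is insensitive to the congestion around the carboxyl carbon.

Step 11
Reactants: 18 methyl (2S)-2-[(1S,2S,3S)-3-(tert-butyldimethylsilyloxy)-2-methylcyclopentyl]-2,3-diethyl-3-ethenylpent-4-enoate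
Product: 19 methyl (2S)-2-[(1S,2S,3S)-3-hydroxy-2-methylcyclopentyl]-2,3-diethyl-3-ethenylpent-4-enoate
Conditions: HF·pyridine, THF/pyridine, 0 °C to rt
Reagents that add atoms: none
Why: Fluoride-mediated cleavage of the silyl ether, after which the hydroxyl is trans to the ester-bearing arm and cannot lactonise.

Step 12
Reactants: 19 methyl (2S)-2-[(1S,2S,3S)-3-hydroxy-2-methylcyclopentyl]-2,3-diethyl-3-ethenylpent-4-enoate
Product: 21 methyl (2S)-2-[(1S,2R)-2-methyl-3-oxocyclopentyl]-2,3-diethyl-3-ethenylpent-4-enoate, via cis-methyl ketone 20 (not isolated)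
Conditions: Dess–Martin periodinane, NaHCO3, CH2Cl2, rt; crude ketone then K2CO3 (cat.), MeOH, rt
Reagents that add atoms: none
Why: Dess–Martin oxidation gives the ketone, and base-mediated enolisation then equilibrates the α-stereocentre C3 to the thermodynamically favoured arrangement with the methyl trans to the bulky C3a substituent.

Step 13
Reactants: 21 methyl (2S)-2-[(1S,2R)-2-methyl-3-oxocyclopentyl]-2,3-diethyl-3-ethenylpent-4-enoate
Product: 23 methyl (2S)-2-[(1S,5R)-5-methyl-4-oxocyclopent-2-en-1-yl]-2,3-diethyl-3-ethenylpent-4-enoate, via silyl enol ether 22 (not isolated)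
Conditions: LDA, TMSCl, THF, −78 °C; then Pd(OAc)2 (1.1 equiv), MeCN, rt
Reagents that add atoms: none
Why: Saegusa–Ito oxidation, in which LDA removes a proton from the less hindered C1 methylene, the silyl enol ether 22 is palladated at C1 and β-hydride elimination from C7a gives the C1=C7a enone (the C4 ester has no α-hydrogen).

Step 14
Reactants: 23 methyl (2S)-2-[(1S,5R)-5-methyl-4-oxocyclopent-2-en-1-yl]-2,3-diethyl-3-ethenylpent-4-enoate
Product: 25 methyl (2S)-2-[(1S,2R,4R,5S)-2,4-dimethyl-3-oxo-5-(prop-1-en-2-yl)cyclopentyl]-2,3-diethyl-3-ethenylpent-4-enoate, via magnesium enolate 24 (not isolated)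
Conditions: CH2=C(CH3)MgBr (3 equiv), CuI (1.5 equiv), THF, −78 to −40 °C; then MeI, DMPU, −40 to 0 °C
Reagents that add atoms: isopropenylmagnesium bromide, CC(=C)[Mg]Br; iodomethane, CI
Why: Organocuprate conjugate addition followed by enolate alkylation, in which isopropenyl adds to C7a anti to the large C3a substituent and the regiodefined enolate 24 is methylated at C1 anti to the new isopropenyl group, giving the all-trans cyclopentanone, which is also the thermodynamic arrangement.

Step 15
Reactants: 25 methyl (2S)-2-[(1S,2R,4R,5S)-2,4-dimethyl-3-oxo-5-(prop-1-en-2-yl)cyclopentyl]-2,3-diethyl-3-ethenylpent-4-enoate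
Product: 26 methyl (1R,3R,3aS,4S,5R,7aS)-5-ethenyl-4,5-diethyl-1,3,7-trimethyl-2-oxo-2,3,3a,4,5,7a-hexahydro-1H-indene-4-carboxylate
Conditions: Hoveyda–Grubbs II (10 mol %), toluene (5 mM), 80 °C, argon sparge
Reagents that add atoms: none
Why: The ruthenium alkylidene exchanges onto one of the two C5 vinyl groups (the 1,1-disubstituted isopropenyl group does not load), adds intramolecularly across the isopropenyl alkene to give a ruthenacyclobutane and cycloreverts to the C6=C7 alkene and a methylidene that leaves as ethylene. The closest known reaction type is the desymmetrising ring-closing metathesis of trienes in which two identical vinyl groups sit on a prochiral quaternary carbon, run under substrate or chiral-alkylidene control. The ring is closed as a cyclohexene by joining the two ends of a 1,7-diene (C6 to C7), fused trans to the cyclopentanone because the C3a and C7a arms are already trans; the two vinyl groups cannot close with each other, and high dilution suppresses intermolecular metathesis. The new stereocentre C5 is fixed by which vinyl group enters the ring, and this is governed by the existing C4, C3a and C7a centres: in the half-chair imposed by the trans fusion the C4 ethyl group must be axial, and the two spectator groups at C5 take one pseudoaxial and one pseudoequatorial site. The slimmer, planar vinyl group is expected to take the pseudoaxial site anti to the axial C4 ethyl group while the C5 ethyl group goes pseudoequatorial, which leaves the two ethyl groups cis and the vinyl group cis to the ester, as in 26. The step therefore needs selectivity between diastereotopic vinyl groups, and because the substrate bias is expected to be modest, a chiral Ru or Mo alkylidene in its matched sense is held ready to reinforce it.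

Step 16
Reactants: 26 methyl (1R,3R,3aS,4S,5R,7aS)-5-ethenyl-4,5-diethyl-1,3,7-trimethyl-2-oxo-2,3,3a,4,5,7a-hexahydro-1H-indene-4-carboxylate; 27 iodobenzene
Product: 28 methyl (1R,3R,3aS,4S,5R,7aS)-4,5-diethyl-1,3,7-trimethyl-2-oxo-5-[(E)-2-phenylethenyl]-2,3,3a,4,5,7a-hexahydro-1H-indene-4-carboxylate
Conditions: Pd(OAc)2 (10 mol %), P(o-tol)3, Et3N, DMF, 100 °C
Reagents that add atoms: none
Why: Mizoroki–Heck reaction, in which the arylpalladium species adds to the only monosubstituted alkene with phenyl on the terminal carbon and, since C5 bears no hydrogen, β-hydride elimination can occur only from the benzylic carbon, giving the E-styrene without double-bond migration.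

Step 17
Reactants: 28 methyl (1R,3R,3aS,4S,5R,7aS)-4,5-diethyl-1,3,7-trimethyl-2-oxo-5-[(E)-2-phenylethenyl]-2,3,3a,4,5,7a-hexahydro-1H-indene-4-carboxylate
Product: 29 dinorspiculoic acid A
Conditions: LiI, pyridine, reflux; 1 M HCl work-up
Reagents that add atoms: none
Why: Nucleophilic demethylation, in which iodide attacks the ester methyl group (SN2, alkyl–oxygen cleavage), so the congestion around the carbonyl is irrelevant and the already thermodynamic α-centres of the ketone are not at risk.

Compound list
1 | 2-methylcyclopent-2-en-1-one | CC1=CCCC1=O | starting material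
2 | (R)-2-methylcyclopent-2-en-1-ol | CC1=CCC[C@H]1O | intermediate
3 | triethyl orthobutyrate (1,1,1-triethoxybutane) | CCCC(OCC)(OCC)OCC | starting material
4 | ketene acetal, 1-ethoxy-1-{[(1R)-2-methylcyclopent-2-en-1-yl]oxy}but-1-ene | CCC=C(OCC)O[C@@H]1CCC=C1C | intermediate
5 | ethyl 2-[(1R)-2-methylcyclopent-2-en-1-yl]butanoate (α-epimers) | CCOC(=O)C(CC)[C@H]1CCC=C1C | intermediate
6 | alkylborane from 5, boron at C2 and hydrogen at C3 anti to the side chain (shown as RBH2) | CCOC(=O)C(CC)[C@H]1CC[C@H](B)[C@H]1C | intermediate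
7 | ethyl 2-[(1S,2S,3S)-3-hydroxy-2-methylcyclopentyl]butanoate (ring methyl cis to side chain, OH trans to both) | CCOC(=O)C(CC)[C@H]1CC[C@H](O)[C@H]1C | intermediate
8 | ethyl 2-[(1S,2S,3S)-3-(tert-butyldimethylsilyloxy)-2-methylcyclopentyl]butanoate | CCOC(=O)C(CC)[C@H]1CC[C@H](O[Si](C)(C)C(C)(C)C)[C@H]1C | intermediate
9 | 2-[(1S,2S,3S)-3-(tert-butyldimethylsilyloxy)-2-methylcyclopentyl]butanoic acid | CCC(C(=O)O)[C@H]1CC[C@H](O[Si](C)(C)C(C)(C)C)[C@H]1C | intermediate
10 | ethyl pent-2-ynoate | CCC#CC(=O)OCC | starting material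
11 | alkenylcopper adduct, ethyl (2Z)-2-cuprio-3-ethylpenta-2,4-dienoate (Cu cis to vinyl) | CCOC(=O)/C([Cu])=C(CC)/C=C | intermediate
12 | ethyl (2E)-3-ethylpenta-2,4-dienoate | CCOC(=O)/C=C(CC)/C=C | intermediate
13 | (2E)-3-ethylpenta-2,4-dien-1-ol | OC/C=C(CC)/C=C | intermediate
14 | (2E)-3-ethylpenta-2,4-dien-1-yl 2-[(1S,2S,3S)-3-(tert-butyldimethylsilyloxy)-2-methylcyclopentyl]butanoate | C=C/C(CC)=C/COC(=O)C(CC)[C@H]1CC[C@H](O[Si](C)(C)C(C)(C)C)[C@H]1C | intermediate
15 | trimethylsilyl ketene acetal of 14 | C=C/C(CC)=C/COC(O[Si](C)(C)C)=C(CC)[C@H]1CC[C@H](O[Si](C)(C)C(C)(C)C)[C@H]1C | intermediate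
16 | trimethylsilyl ester of 17 | C1[C@@H]([C@H](C)[C@@H](O[Si](C)(C)C(C)(C)C)C1)[C@](C(CC)(C=C)C=C)(CC)C(=O)O[Si](C)(C)C | intermediate
17 | (2S)-2-[(1S,2S,3S)-3-(tert-butyldimethylsilyloxy)-2-methylcyclopentyl]-2,3-diethyl-3-ethenylpent-4-enoic acid | C1[C@@H]([C@H](C)[C@@H](O[Si](C)(C)C(C)(C)C)C1)[C@](C(CC)(C=C)C=C)(CC)C(=O)O | intermediate
18 | methyl (2S)-2-[(1S,2S,3S)-3-(tert-butyldimethylsilyloxy)-2-methylcyclopentyl]-2,3-diethyl-3-ethenylpent-4-enoate | C1[C@@H]([C@H](C)[C@@H](O[Si](C)(C)C(C)(C)C)C1)[C@](C(CC)(C=C)C=C)(CC)C(=O)OC | intermediate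
19 | methyl (2S)-2-[(1S,2S,3S)-3-hydroxy-2-methylcyclopentyl]-2,3-diethyl-3-ethenylpent-4-enoate | C1[C@@H]([C@H](C)[C@@H](O)C1)[C@](C(CC)(C=C)C=C)(CC)C(=O)OC | intermediate
20 | methyl (2S)-2-[(1S,2S)-2-methyl-3-oxocyclopentyl]-2,3-diethyl-3-ethenylpent-4-enoate (ring methyl cis to side chain) | C1[C@@H]([C@H](C)C(=O)C1)[C@](C(CC)(C=C)C=C)(CC)C(=O)OC | intermediate
21 | methyl (2S)-2-[(1S,2R)-2-methyl-3-oxocyclopentyl]-2,3-diethyl-3-ethenylpent-4-enoate (ring methyl trans to side chain) | C1[C@@H]([C@@H](C)C(=O)C1)[C@](C(CC)(C=C)C=C)(CC)C(=O)OC | intermediate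
22 | trimethylsilyl enol ether of 21 (C1=C2 enol ether) | C1[C@@H]([C@@H](C)C(O[Si](C)(C)C)=C1)[C@](C(CC)(C=C)C=C)(CC)C(=O)OC | intermediate
23 | methyl (2S)-2-[(1S,5R)-5-methyl-4-oxocyclopent-2-en-1-yl]-2,3-diethyl-3-ethenylpent-4-enoate | C1=CC(=O)[C@H](C)[C@H]1[C@](C(CC)(C=C)C=C)(CC)C(=O)OC | intermediate
24 | bromomagnesium enolate (C1=C2) after isopropenyl addition at C7a | C=C(C)[C@H]1[C@@H]([C@@H](C)C(O[Mg]Br)=C1)[C@](C(CC)(C=C)C=C)(CC)C(=O)OC | intermediate
25 | methyl (2S)-2-[(1S,2R,4R,5S)-2,4-dimethyl-3-oxo-5-(prop-1-en-2-yl)cyclopentyl]-2,3-diethyl-3-ethenylpent-4-enoate (all-trans ring; metathesis precursor) | C=C(C)[C@H]1[C@@H]([C@@H](C)C(=O)[C@@H]1C)[C@](C(CC)(C=C)C=C)(CC)C(=O)OC | intermediate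
26 | methyl (1R,3R,3aS,4S,5R,7aS)-5-ethenyl-4,5-diethyl-1,3,7-trimethyl-2-oxo-2,3,3a,4,5,7a-hexahydro-1H-indene-4-carboxylate | CC[C@@]1(C=C)C=C(C)[C@H]2[C@@H]([C@@H](C)C(=O)[C@@H]2C)[C@]1(CC)C(=O)OC | intermediate
27 | iodobenzene | Ic1ccccc1 | starting material
28 | methyl (1R,3R,3aS,4S,5R,7aS)-4,5-diethyl-1,3,7-trimethyl-2-oxo-5-[(E)-2-phenylethenyl]-2,3,3a,4,5,7a-hexahydro-1H-indene-4-carboxylate | CC[C@@]1(/C=C/c2ccccc2)C=C(C)[C@H]2[C@@H]([C@@H](C)C(=O)[C@@H]2C)[C@]1(CC)C(=O)OC | intermediate
29 | dinorspiculoic acid A, (1R,3R,3aS,4S,5R,7aS)-4,5-diethyl-1,3,7-trimethyl-2-oxo-5-[(E)-2-phenylethenyl]-2,3,3a,4,5,7a-hexahydro-1H-indene-4-carboxylic acid | CC[C@@]1(/C=C/c2ccccc2)C=C(C)[C@H]2[C@@H]([C@@H](C)C(=O)[C@@H]2C)[C@]1(CC)C(=O)O | target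

Total step count: 17. Longest linear sequence: 15 steps (steps 1–5 and 8–17); steps 6–7 form the dienol branch.

Steps most likely to fail

Step 15. The alkylidene may load only slowly on the neopentyl-type vinyl groups, or load irreversibly on either of them, so that little selection between the two diastereotopic groups takes place. The fallback is a relay ring-closing metathesis that sets out from enone 23. The conjugate addition of step 14 is run with the cuprate made from (Z)-allyl 3-iodobut-2-enyl ether (iodine–lithium exchange, then CuI), again followed by MeI. This gives methyl (2S)-2-[(1S,2R,4R,5S)-5-[(2Z)-4-(allyloxy)but-2-en-2-yl]-2,4-dimethyl-3-oxocyclopentyl]-2,3-diethyl-3-ethenylpent-4-enoate F1, in which the isopropenyl terminus carries an allyloxymethyl arm. The catalyst then loads on the unhindered allyl ether, expels 2,5-dihydrofuran and so places the alkylidene on C7. The choice between the two C5 vinyl groups is then made in the ring-closing event itself, and the product is ester 26, where the route is rejoined.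

Step 9. Enolisation of the congested α-branched ester may be incomplete, or face selection at C4 during the rearrangement may be insufficient. The fallback sets out from ester 5 and runs the rearrangement before the ring is oxidised.
- Saponification gives 2-[(1R)-2-methylcyclopent-2-en-1-yl]butanoic acid F2.
- Carbodiimide coupling with dienol 13 gives (2E)-3-ethylpenta-2,4-dien-1-yl 2-[(1R)-2-methylcyclopent-2-en-1-yl]butanoate F3.
- Ireland–Claisen rearrangement on this flatter, silyl-ether-free ring (in-plane C3 methyl on one flank, CH2 on the other) gives (2S)-2,3-diethyl-3-ethenyl-2-[(1S)-2-methylcyclopent-2-en-1-yl]pent-4-enoic acid F4.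
- Methylation with MeI and K2CO3 gives the methyl ester of that acid F5.
- mCPBA epoxidises the trisubstituted ring alkene selectively, anti to the side chain, to give the epoxy ester F6.
- A Lewis-acid Meinwald rearrangement (1,2-hydride shift from C2 to C3, for example with MgBr2·OEt2) followed by base equilibration gives ketone 21, where the route is rejoined.

Step 14. The 1,4-addition next to the fully substituted C4 centre may be slow, with 1,2-addition gaining ground, or the enolate may equilibrate during methylation and be methylated at C3. The fallback sets out from enone 23 and separates the two bond formations. Rhodium-catalysed conjugate addition of isopropenylboronic acid pinacol ester ([Rh(cod)OH]2, aqueous dioxane) gives methyl (2S)-2-[(1S,2R,5R)-2-methyl-3-oxo-5-(prop-1-en-2-yl)cyclopentyl]-2,3-diethyl-3-ethenylpent-4-enoate F7, with isopropenyl anti to the C3a substituent. Kinetic deprotonation of the C1 methylene with LDA and alkylation with MeI then give 25, where the route is rejoined.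

Further compounds
F1 | step 15 | methyl (2S)-2-[(1S,2R,4R,5S)-5-[(2Z)-4-(allyloxy)but-2-en-2-yl]-2,4-dimethyl-3-oxocyclopentyl]-2,3-diethyl-3-ethenylpent-4-enoate | C=CCOC/C=C(C)\[C@H]1[C@@H]([C@@H](C)C(=O)[C@@H]1C)[C@](C(CC)(C=C)C=C)(CC)C(=O)OC
F2 | step 9 | 2-[(1R)-2-methylcyclopent-2-en-1-yl]butanoic acid | CCC(C(=O)O)[C@H]1CCC=C1C
F3 | step 9 | (2E)-3-ethylpenta-2,4-dien-1-yl 2-[(1R)-2-methylcyclopent-2-en-1-yl]butanoate | C=C/C(CC)=C/COC(=O)C(CC)[C@H]1CCC=C1C
F4 | step 9 | (2S)-2,3-diethyl-3-ethenyl-2-[(1S)-2-methylcyclopent-2-en-1-yl]pent-4-enoic acid | C1[C@@H](C(C)=CC1)[C@](C(CC)(C=C)C=C)(CC)C(=O)O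
F5 | step 9 | methyl (2S)-2,3-diethyl-3-ethenyl-2-[(1S)-2-methylcyclopent-2-en-1-yl]pent-4-enoate | C1[C@@H](C(C)=CC1)[C@](C(CC)(C=C)C=C)(CC)C(=O)OC
F6 | step 9 | epoxy ester, methyl (2S)-2,3-diethyl-3-ethenyl-2-(1-methyl-6-oxabicyclo[3.1.0]hexan-2-yl)pent-4-enoate with the epoxide anti to the side chain | C1[C@@H]([C@@]2(C)O[C@H]2C1)[C@](C(CC)(C=C)C=C)(CC)C(=O)OC
F7 | step 14 | methyl (2S)-2-[(1S,2R,5R)-2-methyl-3-oxo-5-(prop-1-en-2-yl)cyclopentyl]-2,3-diethyl-3-ethenylpent-4-enoate | C=C(C)[C@H]1[C@@H]([C@@H](C)C(=O)C1)[C@](C(CC)(C=C)C=C)(CC)C(=O)OC
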